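The route rests on disconnecting ring B, the furan-2(5H)-one (O1, C2, C3, C4, C5), at its C2–C3 bond. In one operation, iodine–lithium exchange on a (Z)-3-iodoallyl phenyl carbonate generates a vinyllithium at C3 that attacks the carbonate carbon C2 on O1 and closes the butenolide by 5-exo-trig acyl substitution. The step exploits the cis relationship of C3 and the O1-bearing C5 methylene across the C3=C4 double bond. The precursor, an acyclic iodo-trienyl carbonate carrying the acetal-masked chain, comes from anti-carbomagnesiation of prop-2-yn-1-ol with a farnesol-derived dienyl Grignard reagent. A Z-selective Horner–Wadsworth–Emmons reaction with a chiral phosphono lactone finally adds ring A.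

Key step: step 8

Remark: (2E,6E)-farnesol is taken as the commercial single isomer; ring B is numbered as furan-2(5H)-one, ring A is the α-alkylidene-γ-butyrolactone, and PPTS is pyridinium p-toluenesulfonate.

Step 1
Reactants: 1 (2E,6E)-farnesol
Product: 3 (2E,6E)-9-(3,3-dimethyloxiran-2-yl)-3,7-dimethylnona-2,6-dien-1-ol (racemic), via bromohydrin 2 (not isolated)
Conditions: NBS, THF/H2O (2:1), 0 °C; then K2CO3, MeOH, rt
Reagents that add atoms: water, O; N-bromosuccinimide, O=C1CCC(=O)N1Br (its bromine reaches only intermediate 2)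
Why: Terminal-selective bromohydrin formation on the most accessible, electron-rich trisubstituted alkene in aqueous THF, followed by base-induced ring closure (intramolecular Williamson reaction), should give the racemic terminal epoxide, whose stereocentre is destroyed in step 2.

Step 2
Reactants: 3 (2E,6E)-9-(3,3-dimethyloxiran-2-yl)-3,7-dimethylnona-2,6-dien-1-ol
Product: 4 (4E,8E)-10-hydroxy-4,8-dimethyldeca-4,8-dienal
Conditions: HIO4·2H2O, THF/H2O, 0 °C
Reagents that add atoms: none
Why: Periodic acid hydrolyses the epoxide to the vicinal diol and cleaves it in the same flask (Malaprade glycol cleavage) to the aldehyde and acetone, leaving the allylic alcohol and both alkenes untouched.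

Step 3
Reactants: 4 (4E,8E)-10-hydroxy-4,8-dimethyldeca-4,8-dienal
Product: 5 (2E,6E)-10,10-dimethoxy-3,7-dimethyldeca-2,6-dien-1-ol
Conditions: HC(OMe)3, MeOH, PPTS (cat.), rt
Reagents that add atoms: trimethyl orthoformate, COC(OC)OC; methanol, CO
Why: Acid-catalysed acetalisation with orthoformate as water scavenger masks the aldehyde against the organolithium and magnesium reagents of steps 6 and 8 while the primary allylic alcohol stays free.

Step 4
Reactants: 5 (2E,6E)-10,10-dimethoxy-3,7-dimethyldeca-2,6-dien-1-ol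
Product: 6 (2E,6E)-10,10-dimethoxy-3,7-dimethyldeca-2,6-dienal
Conditions: MnO2, CH2Cl2, rt
Reagents that add atoms: none
Why: Manganese dioxide oxidises allylic alcohols chemoselectively to the enal with retention of the 2E geometry.

Step 5
Reactants: 6 (2E,6E)-10,10-dimethoxy-3,7-dimethyldeca-2,6-dienal
Product: 7 (1E,3E,7E)-1-iodo-11,11-dimethoxy-4,8-dimethylundeca-1,3,7-triene
Conditions: CrCl2, CHI3, THF/dioxane (1:6), 0 °C to rt, dark
Reagents that add atoms: iodoform, IC(I)I
Why: Takai olefination, in which the gem-dichromium species formed from iodoform and CrCl2 (divalent chromium) adds to the aldehyde and eliminates to give the E-iodoalkene preferentially; the minor 1Z isomer is to be removed by chromatography.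

Step 6
Reactants: 7 (1E,3E,7E)-1-iodo-11,11-dimethoxy-4,8-dimethylundeca-1,3,7-triene; 8 prop-2-yn-1-ol
Product: 13 (2Z)-3-iodo-2-[(1E,3E,7E)-11,11-dimethoxy-4,8-dimethylundeca-1,3,7-trien-1-yl]prop-2-en-1-ol, via bromomagnesium prop-2-yn-1-olate 9 (not isolated), via dienyllithium 10 (not isolated), via alkenylmagnesium alkoxide 11 (not isolated), via oxamagnesacycle 12 (not isolated)
Conditions: 8, EtMgBr (1 equiv), THF, 0 °C; separately 7, t-BuLi (2 equiv), Et2O, −78 °C; combine, CuI (15 mol%), −20 °C to rt; then I2, THF, −40 to 0 °C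
Reagents that add atoms: iodine, II
Why: Iodine–lithium exchange with retention and transmetallation give an alkenylmagnesium alkoxide that undergoes copper-catalysed anti-carbomagnesiation of the propargylic alkoxide, the dienyl group going to the internal alkyne carbon and magnesium to the terminal carbon within a five-membered chelate, so that iodinolysis with retention fixes iodine cis to CH2OH (2Z).

Step 7
Reactants: 13 (2Z)-3-iodo-2-[(1E,3E,7E)-11,11-dimethoxy-4,8-dimethylundeca-1,3,7-trien-1-yl]prop-2-en-1-ol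
Product: 14 (2Z)-3-iodo-2-[(1E,3E,7E)-11,11-dimethoxy-4,8-dimethylundeca-1,3,7-trien-1-yl]prop-2-en-1-yl phenyl carbonate
Conditions: PhOCOCl, pyridine, CH2Cl2, 0 °C
Reagents that add atoms: phenyl chloroformate, O=C(Cl)Oc1ccccc1
Why: Acylation of the primary alcohol by the chloroformate (carbonate formation) places the future C2 carbonyl on O1 and provides phenoxide as a leaving group that is better than the ring alkoxide.

Step 8
Reactants: 14 (2Z)-3-iodo-2-[(1E,3E,7E)-11,11-dimethoxy-4,8-dimethylundeca-1,3,7-trien-1-yl]prop-2-en-1-yl phenyl carbonate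
Product: 17 4-[(1E,3E,7E)-11,11-dimethoxy-4,8-dimethylundeca-1,3,7-trien-1-yl]furan-2(5H)-one, via vinyllithium 15 (not isolated), via lithium hemiketal alkoxide 16 (not isolated)
Conditions: t-BuLi (2.05 equiv), THF/Et2O/pentane (4:1:1), −100 °C, then −78 °C; AcOH quench
Reagents that add atoms: none
Why: t-BuLi should exchange the vinylic iodine faster than it adds to the carbonate, giving a configurationally stable (Z)-vinyllithium whose carbanion (future C3) sits cis to the CH2O–C(=O)OPh arm. This carbanion attacks the carbonate carbon (future C2), forming the C3–C2 bond and the tetrahedral alkoxide 16, which expels phenoxide to give the furan-2(5H)-one. The closest known reaction type is the Parham cyclisation, that is, halogen–lithium exchange followed by intramolecular acylation by an ester, carbamate or carbonate. Ring B is closed in the 5-exo-trig mode. No stereocentre is formed; the selectivity needed is that exchange and ring closure outrun intermolecular attack on the carbonate and that the alkene geometry is kept. The 2Z geometry fixed by the chelate in step 6, the temperature of −100 °C and the five-membered transition state should secure this.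

Step 9
Reactants: 17 4-[(1E,3E,7E)-11,11-dimethoxy-4,8-dimethylundeca-1,3,7-trien-1-yl]furan-2(5H)-one
Product: 18 (4E,8E,10E)-4,8-dimethyl-11-(5-oxo-2,5-dihydrofuran-3-yl)undeca-4,8,10-trienal
Conditions: PPTS (cat.), acetone/H2O (9:1), 45 °C
Reagents that add atoms: water, O
Why: Mild acid-catalysed acetal hydrolysis frees the aldehyde without touching the butenolide or the conjugated triene.

Step 10
Reactants: 19 methyl 4-chloro-4-oxobutanoate; 20 (2-methylprop-1-en-1-yl)magnesium bromide
Product: 21 methyl 6-methyl-4-oxohept-5-enoate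
Conditions: CuI (10 mol%), THF, −40 °C
Reagents that add atoms: none
Why: Copper-catalysed acylation of the alkenyl Grignard reagent by the acid chloride is much faster than its attack on the methyl ester or on the ketone formed, so the enone should be obtained.

Step 11
Reactants: 21 methyl 6-methyl-4-oxohept-5-enoate
Product: 23 (5R)-5-(2-methylprop-1-en-1-yl)dihydrofuran-2(3H)-one, via hydroxy ester 22 (not isolated)
Conditions: (S)-1-methyl-3,3-diphenyltetrahydro-1H,3H-pyrrolo[1,2-c][1,3,2]oxazaborole (10 mol%), BH3·SMe2, THF, −20 °C; MeOH; then PPTS (cat.), toluene, 40 °C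
Reagents that add atoms: none
Why: Corey–Bakshi–Shibata reduction, in which the alkenyl group acts as the large substituent so that the (S)-oxazaborolidine should deliver hydride to the face giving the (R)-allylic alcohol, which lactonises under mild acid (intramolecular transesterification) without ionising the allylic C–O bond.

Step 12
Reactants: 23 (5R)-5-(2-methylprop-1-en-1-yl)dihydrofuran-2(3H)-one
Product: 26 (5R)-3-(diphenoxyphosphoryl)-5-(2-methylprop-1-en-1-yl)dihydrofuran-2(3H)-one (mixture of C3 epimers), via lithium enolate 24 (not isolated), via phosphonite 25 (not isolated)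
Conditions: LDA, THF, −78 °C; ClP(OPh)2; then 30% H2O2, 0 °C
Reagents that add atoms: diphenyl phosphorochloridite, ClP(Oc1ccccc1)Oc1ccccc1; hydrogen peroxide, OO
Why: The lithium enolate is phosphinylated at carbon by the soft trivalent phosphorus chloride and the phosphonite is oxidised to the phosphonate (enolate C-phosphinylation followed by oxidation); the C3 epimer mixture is irrelevant because C3 becomes sp2 in step 13.

Step 13
Reactants: 18 (4E,8E,10E)-4,8-dimethyl-11-(5-oxo-2,5-dihydrofuran-3-yl)undeca-4,8,10-trienal; 26 (5R)-3-(diphenoxyphosphoryl)-5-(2-methylprop-1-en-1-yl)dihydrofuran-2(3H)-one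
Product: 28 (3Z,5R)-3-[(4E,8E,10E)-4,8-dimethyl-11-(5-oxo-2,5-dihydrofuran-3-yl)undeca-4,8,10-trien-1-ylidene]-5-(2-methylprop-1-en-1-yl)dihydrofuran-2(3H)-one, via sodium phosphonate 27 (not isolated)
Conditions: 26, NaH (0.95 equiv relative to 26), THF, 0 °C; then 18, −78 to −20 °C
Reagents that add atoms: none
Why: Horner–Wadsworth–Emmons olefination with a diaryl phosphonate, whose electron-poor phenoxy groups make the kinetically formed adduct collapse quickly and should therefore place the aldehyde chain cis to the lactone carbonyl (3Z), while the C5 stereocentre set in step 11 is not touched.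

Compound list
1 | (2E,6E)-farnesol, (2E,6E)-3,7,11-trimethyldodeca-2,6,10-trien-1-ol | CC(C)=CCC/C(C)=C/CC/C(C)=C/CO | starting material
2 | (2E,6E)-10-bromo-3,7,11-trimethyldodeca-2,6-diene-1,11-diol (racemic bromohydrin) | CC(C)(O)C(Br)CC/C(C)=C/CC/C(C)=C/CO | intermediate
3 | (2E,6E)-9-(3,3-dimethyloxiran-2-yl)-3,7-dimethylnona-2,6-dien-1-ol (racemic) | CC1(C)OC1CC/C(C)=C/CC/C(C)=C/CO | intermediate
4 | (4E,8E)-10-hydroxy-4,8-dimethyldeca-4,8-dienal | O=CCC/C(C)=C/CC/C(C)=C/CO | intermediate
5 | (2E,6E)-10,10-dimethoxy-3,7-dimethyldeca-2,6-dien-1-ol | COC(OC)CC/C(C)=C/CC/C(C)=C/CO | intermediate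
6 | (2E,6E)-10,10-dimethoxy-3,7-dimethyldeca-2,6-dienal | COC(OC)CC/C(C)=C/CC/C(C)=C/C=O | intermediate
7 | (1E,3E,7E)-1-iodo-11,11-dimethoxy-4,8-dimethylundeca-1,3,7-triene | COC(OC)CC/C(C)=C/CC/C(C)=C/C=C/I | intermediate
8 | prop-2-yn-1-ol | C#CCO | starting material
9 | bromomagnesium prop-2-yn-1-olate | C#CCO[Mg]Br | intermediate
10 | [(1E,3E,7E)-11,11-dimethoxy-4,8-dimethylundeca-1,3,7-trien-1-yl]lithium | COC(OC)CC/C(C)=C/CC/C(C)=C/C=C/[Li] | intermediate
11 | [(1E,3E,7E)-11,11-dimethoxy-4,8-dimethylundeca-1,3,7-trien-1-yl](prop-2-yn-1-olato)magnesium | COC(OC)CC/C(C)=C/CC/C(C)=C/C=C/[Mg]OCC#C | intermediate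
12 | 4-[(1E,3E,7E)-11,11-dimethoxy-4,8-dimethylundeca-1,3,7-trien-1-yl]-2,5-dihydro-1,2-oxamagnesole | COC(OC)CC/C(C)=C/CC/C(C)=C/C=C/C1=C[Mg]OC1 | intermediate
13 | (2Z)-3-iodo-2-[(1E,3E,7E)-11,11-dimethoxy-4,8-dimethylundeca-1,3,7-trien-1-yl]prop-2-en-1-ol | COC(OC)CC/C(C)=C/CC/C(C)=C/C=C/C(CO)=C/I | intermediate
14 | (2Z)-3-iodo-2-[(1E,3E,7E)-11,11-dimethoxy-4,8-dimethylundeca-1,3,7-trien-1-yl]prop-2-en-1-yl phenyl carbonate | COC(OC)CC/C(C)=C/CC/C(C)=C/C=C/C(COC(=O)Oc1ccccc1)=C/I | intermediate
15 | [(1Z,3E,5E,9E)-13,13-dimethoxy-6,10-dimethyl-2-{[(phenoxycarbonyl)oxy]methyl}trideca-1,3,5,9-tetraen-1-yl]lithium | COC(OC)CC/C(C)=C/CC/C(C)=C/C=C/C(COC(=O)Oc1ccccc1)=C/[Li] | intermediate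
16 | lithium 4-[(1E,3E,7E)-11,11-dimethoxy-4,8-dimethylundeca-1,3,7-trien-1-yl]-2-phenoxy-2,5-dihydrofuran-2-olate (racemic) | COC(OC)CC/C(C)=C/CC/C(C)=C/C=C/C1=CC(O[Li])(Oc2ccccc2)OC1 | intermediate
17 | 4-[(1E,3E,7E)-11,11-dimethoxy-4,8-dimethylundeca-1,3,7-trien-1-yl]furan-2(5H)-one | COC(OC)CC/C(C)=C/CC/C(C)=C/C=C/C1=CC(=O)OC1 | intermediate
18 | (4E,8E,10E)-4,8-dimethyl-11-(5-oxo-2,5-dihydrofuran-3-yl)undeca-4,8,10-trienal | O=CCC/C(C)=C/CC/C(C)=C/C=C/C1=CC(=O)OC1 | intermediate
19 | methyl 4-chloro-4-oxobutanoate | COC(=O)CCC(Cl)=O | starting material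
20 | (2-methylprop-1-en-1-yl)magnesium bromide | CC(C)=C[Mg]Br | starting material
21 | methyl 6-methyl-4-oxohept-5-enoate | CC(C)=CC(=O)CCC(=O)OC | intermediate
22 | methyl (4R)-4-hydroxy-6-methylhept-5-enoate | CC(C)=C[C@H](O)CCC(=O)OC | intermediate
23 | (5R)-5-(2-methylprop-1-en-1-yl)dihydrofuran-2(3H)-one | CC(C)=C[C@H]1CCC(=O)O1 | intermediate
24 | lithium (2R)-2-(2-methylprop-1-en-1-yl)-2,3-dihydrofuran-5-olate | CC(C)=C[C@H]1CC=C(O[Li])O1 | intermediate
25 | (5R)-3-(diphenoxyphosphanyl)-5-(2-methylprop-1-en-1-yl)dihydrofuran-2(3H)-one (C3 epimers) | CC(C)=C[C@H]1CC(P(Oc2ccccc2)Oc2ccccc2)C(=O)O1 | intermediate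
26 | (5R)-3-(diphenoxyphosphoryl)-5-(2-methylprop-1-en-1-yl)dihydrofuran-2(3H)-one (C3 epimers) | CC(C)=C[C@H]1CC(P(=O)(Oc2ccccc2)Oc2ccccc2)C(=O)O1 | intermediate
27 | sodium (2R)-4-(diphenoxyphosphoryl)-2-(2-methylprop-1-en-1-yl)-2,3-dihydrofuran-5-olate | CC(C)=C[C@H]1CC(P(=O)(Oc2ccccc2)Oc2ccccc2)=C(O[Na])O1 | intermediate
28 | (3Z,5R)-3-[(4E,8E,10E)-4,8-dimethyl-11-(5-oxo-2,5-dihydrofuran-3-yl)undeca-4,8,10-trien-1-ylidene]-5-(2-methylprop-1-en-1-yl)dihydrofuran-2(3H)-one | CC(C)=C[C@H]1C/C(=C/CC/C(C)=C/CC/C(C)=C/C=C/C2=CC(=O)OC2)C(=O)O1 | target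

Total step count: 13. Longest linear sequence: 10 (steps 1 to 9 and step 13).

Steps most likely to fail

Step 6. The dienylmagnesium species may be protonated by the acetylenic C–H or couple with itself faster than it carbometallates the alkoxide, and part of the diene geometry may be lost on the way. The fallback builds ring B on a small fragment by the same ring closure and attaches the chain by olefination. It sets out from prop-2-yn-1-ol 8, which with MeMgBr and CuI (cat.) in THF and then I2 gives (2Z)-3-iodo-2-methylprop-2-en-1-ol F1. Phenyl chloroformate and pyridine convert this into (2Z)-3-iodo-2-methylprop-2-en-1-yl phenyl carbonate F2, and t-BuLi at −100 °C closes it to 4-methylfuran-2(5H)-one F3. Radical bromination (NBS, AIBN, PhCF3, reflux) gives 4-(bromomethyl)furan-2(5H)-one F4, and a Michaelis–Arbuzov reaction with P(OEt)3 gives diethyl [(5-oxo-2,5-dihydrofuran-3-yl)methyl]phosphonate F5. Horner–Wadsworth–Emmons olefination of enal 6 with F5 (LiHMDS, THF, −78 to 0 °C) comes back to the route at 17, so steps 5 to 8 are bypassed.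

Step 8. t-BuLi may add to the carbonate carbonyl, or the vinyllithium may be protonated or eliminate before it cyclises. The fallback is a carbonylative lactonisation catalysed by zerovalent palladium: iodo alcohol 13 is treated with PdCl2(PPh3)2, CO (1 atm) and Et3N in THF at 50 °C. Oxidative addition into the C–I bond, CO insertion and capture of the acylpalladium by the cis hydroxyl should give the butenolide directly. It sets out from 13 and comes back at 17 without new intermediates.

Step 13. The cyclic phosphonate may give eroded Z-selectivity, and proton transfer from the γ-position of the butenolide to the phosphonate anion may compete with olefination. The fallback uses the open-chain form of the reagent, for which Z-selectivity of α-alkyl diaryl phosphonoacetates is better established, and lactonises afterwards. It sets out from keto ester 21: reduction as in step 11 and silylation of hydroxy ester 22 (TBSCl, imidazole, DMF) before it lactonises give methyl (4R)-4-[(tert-butyldimethylsilyl)oxy]-6-methylhept-5-enoate F6. LDA, ClP(OPh)2 and then H2O2 give methyl (4R)-4-[(tert-butyldimethylsilyl)oxy]-2-(diphenoxyphosphoryl)-6-methylhept-5-enoate F7. Olefination of aldehyde 18 with F7 (NaH, THF, −78 to 0 °C) gives methyl (2Z,6E,10E,12E)-2-{(2R)-2-[(tert-butyldimethylsilyl)oxy]-4-methylpent-3-en-1-yl}-6,10-dimethyl-13-(5-oxo-2,5-dihydrofuran-3-yl)trideca-2,6,10,12-tetraenoate F8. HF·pyridine in THF followed by PPTS removes the silyl group and lactonises, coming back to the route at 28.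

Further compounds
F1 | step 6 | (2Z)-3-iodo-2-methylprop-2-en-1-ol | C/C(CO)=C/I
F2 | step 6 | (2Z)-3-iodo-2-methylprop-2-en-1-yl phenyl carbonate | C/C(COC(=O)Oc1ccccc1)=C/I
F3 | step 6 | 4-methylfuran-2(5H)-one | CC1=CC(=O)OC1
F4 | step 6 | 4-(bromomethyl)furan-2(5H)-one | BrCC1=CC(=O)OC1
F5 | step 6 | diethyl [(5-oxo-2,5-dihydrofuran-3-yl)methyl]phosphonate | CCOP(=O)(CC1=CC(=O)OC1)OCC
F0 | step 8 | none | none
F6 | step 13 | methyl (4R)-4-[(tert-butyldimethylsilyl)oxy]-6-methylhept-5-enoate | CC(C)=C[C@H](O[Si](C)(C)C(C)(C)C)CCC(=O)OC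
F7 | step 13 | methyl (4R)-4-[(tert-butyldimethylsilyl)oxy]-2-(diphenoxyphosphoryl)-6-methylhept-5-enoate | CC(C)=C[C@H](O[Si](C)(C)C(C)(C)C)CC(P(=O)(Oc1ccccc1)Oc1ccccc1)C(=O)OC
F8 | step 13 | methyl (2Z,6E,10E,12E)-2-{(2R)-2-[(tert-butyldimethylsilyl)oxy]-4-methylpent-3-en-1-yl}-6,10-dimethyl-13-(5-oxo-2,5-dihydrofuran-3-yl)trideca-2,6,10,12-tetraenoate | CC(C)=C[C@H](O[Si](C)(C)C(C)(C)C)C/C(=C/CC/C(C)=C/CC/C(C)=C/C=C/C1=CC(=O)OC1)C(=O)OC
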